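Take the easy step first: the dusk run holds less solid reagent than the autumn flask, and its last readings of left-handed product climb almost in a straight line.

common to all: left-handed substrate 0.50 M; right-handed substrate 0.50 M
- autumn: solid reagent 1.25 M; the very flask that is asked about, followed so far
- dusk: solid reagent 0.84 M; run made earlier
- flask: solid reagent 1.25 M; time 40 h

- autumn (time / h: left-handed product / %, left-handed substrate / %): 0.500: 0, 50.1; 1.33: 0.1, 48.8; 3.00: 0.3, 47.5; 8.00: 3.4, 45.3
- dusk (time / h: left-handed product / %, left-handed substrate / %): 10.0: 3.5, 44.3; 20.0: 9.6, 39.6; 30.0: 15.8, 34.9; 40.0: 20.8, 30.9

(each reading ± 0.5 percentage points)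

* how much left-handed product there is at 40 h, in percent of the left-handed substrate and right-handed substrate together charged
* the change that raises the amount of left-handed product at 40 h, in percent of the left-handed substrate and right-handed substrate together charged most ("none" if none brings more than 2 percentage points) (larch / oak / none)
* amount of left-handed product at 40 h, in percent of the left-handed substrate and right-handed substrate together charged, after larch

Between 20.0 h and 40.0 h, dusk gains 0.00560 h⁻¹ of the charge per hour, as a fraction, and that line meets zero at 2.86 h. Dividing the gain by the mean left-handed substrate gives 0.0159 h⁻¹: the capture share, the part of the left-handed substrate taken per hour, a pseudo-first-order constant read from dusk.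

Two views part here. The forecast holds that “dissolution scales with the solid load”, and autumn's 3.4% at 8.00 h stands 0.52 percentage points above dusk's line. It gives 27%, picks larch and gives 42% after it.

I hold that solid merely tops the solution up to a fixed partner level, and that the lead is one reading with a scatter of 0.5 points. Dusk made 0.208 M of product from a charge of 0.84 M, so solid outlasts the run, and autumn should repeat dusk's 20.8%. Larch doubles the capture share, which gives me 34.6% from the left-handed half of the charge; I pick larch too.

The flask gives 20.8%, and 34.7% after larch, which adds 14 points against 2.8 points for oak.

    solid reagent ⇌ partner, rate k1*(cs1 - [partner]) while solid is left; crystals form when [partner] > cs1 (solubility = 0.190 M, k = 0.170 h⁻¹)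
    right-handed substrate ⇌ achiral form (K = 0.0710, k = 0.0250 h⁻¹)
    partner + left-handed substrate → left-handed product (k = 0.0990 M⁻¹ h⁻¹)
    left-handed substrate ⇌ achiral form (K = 0.0710, k = 0.0250 h⁻¹)
    partner + right-handed substrate → right-handed product (k = 0.00120 M⁻¹ h⁻¹)

The forecast's view has its region at low charge: at 0.216 M of solid reagent the answer has moved by 5 points. On the flask, the capture share carried from its 20.0 h state over the mean left-handed substrate reckons 21.3% at 40 h. The same flask stopped at 25 h reckons 13.1% from that state, and it holds 12.9%.

(The earlier runs and the new flask stem from a simulated flask for substances that don't exist, and the scatter is random.)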